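Which of birch, elm and oak holds the most product at the end of its run, and how much does each hold? The flasks share their loading and time and differ in temperature, and I have the ochre and red runs to go on.

| setting | ochre | red | birch | oak | elm |
|---|---|---|---|---|---|
| starting material | 0.050 M | 0.050 M | 0.050 M | 0.050 M | 0.050 M |
| second substrate | 2 equiv | 2 equiv | 2.00 equiv | 2.00 equiv | 2.00 equiv |
| free enzyme | 0.014 mol% | 0.022 mol% | 0.01 mol% | 0.01 mol% | 0.01 mol% |
| temperature | −15 °C | 5 °C | −10 °C | 20 °C | 5 °C |
| remark | run made earlier | run made earlier |  |  |  |
| time |  |  | 15 min | 15 min | 15 min |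

| run | time / min | product / % |
|---|---|---|
| ochre | 0.667 | 0.5 |
| ochre | 1.50 | 0.6 |
| ochre | 4.00 | 1.0 |
| ochre | 10.0 | 2.8 |
| red | 0.500 | 1.3 |
| red | 1.33 | 3.7 |
| red | 3.00 | 7.5 |
| red | 5.00 | 12.9 |

(scatter of a reading: 0.3 percentage points)

* the flask with the highest amount of product, in percent of the starting material charged ("all alike" if they lie within 1.5 percentage points) (birch / oak / elm / all alike)
* final product, as a percentage of the starting material charged, in birch
* final product, as a percentage of the starting material charged, in oak
* final product, as a percentage of the starting material charged, in elm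

- what may be going on: free enzyme -> unfolded enzyme; starting material + free enzyme <-> starting complex; second substrate + starting complex <-> ternary complex; ternary complex -> free enzyme + product; free enzyme <-> dormant form

I take the settings in turn, starting with the loading. By hand, at fixed temperature and time, I take product in proportion to the loading of free enzyme. Ochre and red change loading and temperature together, so they cannot test this, and I assume it by dividing the loading out. From its first to its last reading, red gives a slope over loading of 117 min⁻¹. This is the turnover frequency N, the turnovers per minute per enzyme charged. Ochre, over its last two readings, gives 21.4 min⁻¹, a rough reading, since that rise is 1.8 percentage points against a scatter of 0.3 points.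

Next comes time. By hand, at fixed loading and temperature, I take product in proportion to time while the enzyme lasts and the starting material stays near its charge. The red readings lie on a line within the scatter, but they reach only 5.00 min, and these flasks run 15 min.

Last comes temperature. As read from the two runs, N rises by a factor of 5.47 from −15 °C to 5 °C. With a constant factor per degree, I reckon 32.8 min⁻¹ at −10 °C, and 419 min⁻¹ at 20 °C. Elm, at 5 °C, takes red's N directly. Multiplying by loading and time, I expect 4.92% in birch, 17.6% in elm and 62.8% in oak. The oak figure is the weak one: it counts no enzyme going to the unfolded or dormant form, and 20 °C lies above both runs.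

The forecast names oak, with 4.5% in birch, 16.5% in elm and 30% in oak. My oak figure stands higher than its 30%. Of that flask it writes: “Oak is therefore very uncertain.”

The flasks give 5.72% in birch, 17.3% in elm and 22.7% in oak, so oak holds the most, as forecast, with the forecast's oak figure 7.3 points too high.

    free enzyme → unfolded enzyme (k = 0.00150 min⁻¹, Ea = 230 kJ mol⁻¹)
    starting material + free enzyme ⇌ starting complex (K = 250 M⁻¹, k = 5.00 × 10⁵ M⁻¹ min⁻¹, Ea = 16.0 kJ mol⁻¹, ΔH = −47.0 kJ mol⁻¹)
    second substrate + starting complex ⇌ ternary complex (K = 9.30 M⁻¹, k = 17000 M⁻¹ s⁻¹, Ea = 21.0 kJ mol⁻¹, ΔH = −45.0 kJ mol⁻¹)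
    ternary complex → free enzyme + product (k = 260 min⁻¹, Ea = 65.0 kJ mol⁻¹)
    free enzyme ⇌ dormant form (K = 0.830, k = 0.0220 min⁻¹, Ea = 87.0 kJ mol⁻¹, ΔH = 28.0 kJ mol⁻¹)
    (constants at 5 °C)

Over 15 min, oak averages N = 151 min⁻¹, less than the 419 min⁻¹ I reckoned, and half of its turnover of ternary complex into free enzyme and product up to 15 min is done by 5.79 min, earlier than the midpoint of the run at 7.50 min, while at 15.0 min unfolded enzyme holds 41.9% and dormant form 12.7% of the catalyst charged. The repeat of oak at 35 °C averages N = 2.62 min⁻¹, with 0.393% product and >99.9% of the catalyst charged as unfolded enzyme at 15.0 min.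

The earlier runs and the new flask are calculated for substances that don't exist, noise included.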